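**One charge.** The substrate charge stood at 0.050 M in the autumn and dusk runs and in eta, zeta and alpha, so the charges of these flasks differed in reagent.

the same everywhere: substrate 0.050 M

| charge | reagent | remark | time |
|---|---|---|---|
| autumn | 0.13 M | run made earlier |  |
| dusk | 0.18 M | run made earlier |  |
| eta | 0.100 M |  | 30 min |
| zeta | 0.125 M |  | 30 min |
| alpha | 0.150 M |  | 30 min |

| run | time / min | triple product / % | substrate / % |
|---|---|---|---|
| autumn | 2.00 | 0.1 | 58.2 |
| autumn | 5.00 | 1.5 | 29.4 |
| autumn | 10.0 | 5.2 | 10.5 |
| autumn | 15.0 | 6.4 | 5.1 |
| dusk | 2.00 | 0.4 | 47.7 |
| dusk | 5.00 | 2.8 | 17.6 |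
| dusk | 10.0 | 9.1 | 3.6 |
| dusk | 15.0 | 13.3 | 0.8 |

(standard deviation of a reading: 0.5 percentage points)

- final triple product, as a percentage of the substrate charged, for each flask in turn (eta, zeta, alpha)

**Reading the order.** I took r, the rate of triple product between 5.00 min and 15.0 min, as a fraction of the substrate charged. It was 0.00490 /min in autumn and 0.0105 /min in dusk, faster there on a modest rise in reagent. I defined the reagent order of the yield, n, as the logarithm of that rate ratio over the logarithm of the charge ratio: 2.34. Each reading carried 0.5 percentage points, so n was a loose reading.

**My reckoning.** I scaled autumn's 15.0 min yield and r by the charge ratio raised to n, then held the rate steady to 30 min. That gave 7.44%, 12.5% and 19.2%. But autumn's substrate was down to 5.1% by 15.0 min, so I expected the rate to sag and these figures to run high. The ratio of alpha to eta, 2.58, does not depend on the steady rate, so I trusted it more.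

**The result.** The forecast, holding that reagent use “starves the leaner flasks”, gave 8%, 12.5% and 18%, close to my figures but not equal to them. The flasks gave 6.52%, 11.4% and 16.9%, each below my figure, while alpha over eta came to 2.59 against my 2.58. Reckoned the same way on final yields, zeta against eta gives an order of 2.50, beside the 2.34 read from the rates of autumn and dusk.

    substrate + reagent → single product (k = 0.0380 /M/s)
    reagent + single product → bis adduct (k = 0.00380 /M/s)
    reagent + bis adduct → triple product (k = 0.0550 /M/s)
    bis adduct → side product (k = 0.00630 /s)

**The crossing.** Bis adduct forks, and the selectivity factor, reagent step over side step, equals one at 0.115 M reagent. In zeta reagent stood lower at 30.0 min, at 0.0537 M, with side product at 19.1% against triple product at 11.4%. Without the side step zeta reaches 25.7% at 30.0 min, and with that step in place zeta reaches 24.8% at 300 min.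

(The earlier runs and the new flask were computed with constants of no real substance, noise included.)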